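The earlier runs and the new flask were generated by integration for an exercise, noise included.

No reading can show the electrophile at 12 min, because the delta run stops at 2.50 min. The flask repeats the electrophile and nucleophile charges of that run, with twice its free base.

- delta: electrophile 45 mM; nucleophile 42.7 mM; free base 11 mM; run made earlier
- flask: electrophile 45 mM; nucleophile 42.7 mM; free base 22.5 mM; time 12 min

delta run (percent of the electrophile charged)

| time / min | electrophile / % | target / % |
|---|---|---|
| 0.200 | 92 | 11 |
| 0.333 | 87 | 13 |
| 0.500 | 80 | 19 |
| 0.833 | 69 | 27 |
| 1.33 | 57 | 29 |
| 2.50 | 37 | 36 |

(each reading ± 2 percentage points)

1. part of the electrophile that has reacted at 12 min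
2. share of the unused nucleophile that is free and not bound as protonated nucleophile, at 12 min

- the numbers in the tables scatter by 2 percentage points (one standard deviation)
- the earlier runs do not show how much of nucleophile is bound; that part of a forecast is a guess
- no earlier run changes the charge of free base; that part of a forecast is a guess

In the delta run, 37% of the electrophile stood at the last reading, which gives 1.74 min as the apparent half-life, the half-life a first-order loss through that reading must have. Carried to the flask, 12 min counts 6.89 such half-lives, so a constant half-life leaves 0.846% and 99.2% has reacted. The share of free nucleophile stays a guess, since no earlier run shows the bound part.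

The weak link is the constant half-life. The charges are close (45 mM against 42.7 mM), so a second-order loss at equal charges is the other estimate: it leaves one over one plus the count, 12.7%, and 87.3% has reacted. The reckoning therefore expects the answer between these two values, as an estimate and not as a bound.

The forecast gives 97% reacted, “allowing for some slowing” after a first-order extrapolation, and 25% of the unused nucleophile free.

The flask gives 94.3% reacted and 30.5% free.

    acid set free + free base ⇌ salt of the base, settled at all times (K = 3.40 × 10⁵ L mol⁻¹)
    nucleophile + acid set free ⇌ protonated nucleophile, settled at all times (K = 36000 L mol⁻¹)
    free base + target → over-reaction product (k = 0.670 L mol⁻¹ min⁻¹)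
    electrophile + nucleophile → acid set free + target (k = 13.0 L mol⁻¹ min⁻¹)
    electrophile + target → side product (k = 6.20 L mol⁻¹ min⁻¹)

The flask keeps 5.74% of its electrophile at 12 min, which is 4.12 half-lives averaging 2.91 min, longer than the apparent half-life of 1.74 min read from the delta run. The neighbour flask with 73 mM of nucleophile keeps 0.275%, and its half-lives average 1.41 min. The flask is not at rest at 12 min. By 120 min its reacted part reaches 100%, target falls from 38.2% to 34.2%, and side product rises from 55.2% to 63.3%.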